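The cyclohexane ring is cut at C1–C2 and C1–C6. C1, the ring carbon that carries OH and the exocyclic C7, lies between the secondary carbinols C2 and C6, so it can be the carbon of nitromethane (8) added twice to a dialdehyde spanning C2–C3–C4–C5–C6. This double Henry cyclisation closes the six-membered ring and sets C6, C1 and C2 in one operation under thermodynamic control, every ring substituent settling equatorial beside the C5 anchor. The precursor is (R)-2-(benzyloxy)pentanedial (7); the C5 oxygen is a benzyl ether because that group neither migrates to O6 nor leaves under base. The nitro group later becomes the C1 ketone, which receives C7 by axial ylide addition.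

Key step: step 4

Assumption: (R)-2-(but-3-en-1-yl)oxirane is taken to be a purchasable single-enantiomer building block; atom labels C1–C7 follow the target, with C1 the quaternary carbinol carbon, C7 its exocyclic CH2 and C5 the benzoyloxy-bearing carbon.

Step 1
Reactants: 1 (R)-2-(but-3-en-1-yl)oxirane; 2 trimethylsulfonium iodide
Product: 4 (R)-hepta-1,6-dien-3-ol, via sulfonium alkoxide 3 (not isolated)
Conditions: 2 (3.5 equiv), n-BuLi (3.3 equiv), THF, −10 °C to rt
Reagents that add atoms: none
Why: One-carbon homologation of a terminal epoxide by excess dimethylsulfonium methylide: the ylide opens the oxirane at its CH2 and a second equivalent eliminates Me2S from sulfonium alkoxide 3 to leave the vinyl group, and since no bond to the carbinol stereocentre breaks, the R configuration of 1 is carried over.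

Step 2
Reactants: 4 (R)-hepta-1,6-dien-3-ol
Product: 5 (R)-3-(benzyloxy)hepta-1,6-diene
Conditions: NaH, BnBr, Bu4NI (cat.), THF, 0 °C to rt
Reagents that add atoms: benzyl bromide, BrCc1ccccc1
Why: Williamson ether synthesis on the sodium alkoxide of a secondary allylic alcohol; the C–O bond of the stereocentre is not involved, so its configuration is retained.

Step 3
Reactants: 5 (R)-3-(benzyloxy)hepta-1,6-diene
Product: 7 (R)-2-(benzyloxy)pentanedial, via bis-ozonide 6 (not isolated)
Conditions: O3, CH2Cl2, −78 °C; PPh3, −78 °C to rt; aqueous wash, used at once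
Reagents that add atoms: ozone, [O-][O+]=O
Why: Ozonolysis of both terminal alkenes and phosphine reduction of bis-ozonide 6 should give the two formyl groups under neutral conditions, which leaves the α-benzyloxy stereocentre unenolised; the formaldehyde co-product is washed out so that it cannot compete for nitromethane in step 4.

Step 4
Reactants: 7 (R)-2-(benzyloxy)pentanedial; 8 nitromethane
Product: 10 (1R,2S,3R,4R)-4-(benzyloxy)-2-nitrocyclohexane-1,3-diol, via open-chain nitroaldol 9 (not isolated)
Conditions: 8 (1.5 equiv), Et3N (0.3 equiv), MeOH, 0 °C to rt, held until the isomer ratio no longer changes; AcOH quench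
Reagents that add atoms: none
Why: Triethylamine generates the nitronate of 8, which adds to one formyl group of 7 to give nitroaldol 9; deprotonation of 9 at the nitro-bearing carbon and addition to the second formyl group then completes the bonds C1–C6 and C1–C2. The closest known reaction type is the double Henry (nitroaldol) cyclisation of 1,5-dialdehydes with nitromethane, long used to turn glutaraldehyde and periodate-cleaved glycosides into cyclic 2-nitro-1,3-diols. The single ring formed, the cyclohexane, closes in a 6-exo-trig mode, the secondary nitronate carbon attacking the exocyclic C=O. C6, C1 and C2 are set under thermodynamic control: both additions are reversible and C1 epimerises through its nitronate, so the chair in which the fixed C5 benzyloxy group is equatorial should collect C6–OH, C1–NO2 and C2–OH in equatorial positions, which places C6–O trans to C5–O and cis to C2–O. The step needs this diastereoselectivity and an untouched C5 centre; a catalytic weak base keeps the bulk of the material as the neutral nitro-diol, for which the all-equatorial isomer is the energy minimum, and limits enolisation of the α-alkoxy aldehyde, while the benzyl ether can neither migrate to the new C6 hydroxyl nor be lost.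

Step 5
Reactants: 10 (1R,2S,3R,4R)-4-(benzyloxy)-2-nitrocyclohexane-1,3-diol
Product: 11 (1R,2S,3R,4R)-4-(benzyloxy)-1,3-bis[(tert-butyldimethylsilyl)oxy]-2-nitrocyclohexane
Conditions: TBSOTf (2.6 equiv), 2,6-lutidine (4 equiv), CH2Cl2, −78 to 0 °C
Reagents that add atoms: tert-butyldimethylsilyl triflate, CC(C)(C)[Si](C)(C)OS(=O)(=O)C(F)(F)F
Why: Silylation of both secondary hydroxyls with a silyl triflate and a hindered pyridine base proceeds at low temperature without forming the alkoxide that would start a retro-Henry cleavage; no stereocentre is touched.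

Step 6
Reactants: 11 (1R,2S,3R,4R)-4-(benzyloxy)-1,3-bis[(tert-butyldimethylsilyl)oxy]-2-nitrocyclohexane
Product: 13 (2S,3R,6R)-3-(benzyloxy)-2,6-bis[(tert-butyldimethylsilyl)oxy]cyclohexan-1-one, via sodium nitronate 12 (not isolated)
Conditions: NaOMe (1.1 equiv), MeOH/CH2Cl2, 0 °C; O3, −78 °C; N2 purge, pH 7 buffer
Reagents that add atoms: ozone, [O-][O+]=O
Why: Oxidative Nef reaction: methoxide converts the secondary nitro group into sodium nitronate 12, whose C=N bond is cleaved by ozone to the C1 ketone with loss of nitrite; with O2 and O6 silylated no retro-Henry path exists, and the cold, neutral work-up should leave C2 and C6 unenolised.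

Step 7
Reactants: 13 (2S,3R,6R)-3-(benzyloxy)-2,6-bis[(tert-butyldimethylsilyl)oxy]cyclohexan-1-one; 2 trimethylsulfonium iodide
Product: 15 (3S,4S,5R,8R)-5-(benzyloxy)-4,8-bis[(tert-butyldimethylsilyl)oxy]-1-oxaspiro[2.5]octane, via betaine 14 (not isolated)
Conditions: 2 (1.3 equiv), n-BuLi (1.2 equiv), THF, −10 °C; then 13, −10 to 0 °C
Reagents that add atoms: none
Why: Corey–Chaykovsky epoxidation: the small, irreversibly adding dimethylsulfonium methylide should attack the carbonyl of the all-equatorial chair of 13 along the axial direction, so that betaine 14 closes with C7 axial and the C1 oxygen equatorial, trans to the oxygens on C2 and C6, which is the C1 configuration of the target.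

Step 8
Reactants: 15 (3S,4S,5R,8R)-5-(benzyloxy)-4,8-bis[(tert-butyldimethylsilyl)oxy]-1-oxaspiro[2.5]octane; 16 benzoic acid
Product: 17 [(1S,2R,5R,6S)-5-(benzyloxy)-2,6-bis[(tert-butyldimethylsilyl)oxy]-1-hydroxycyclohexyl]methyl benzoate
Conditions: 16 (2 equiv), PhCO2Cs (0.3 equiv), DMF, 80 °C
Reagents that add atoms: none
Why: Nucleophilic ring opening of a 2,2-disubstituted oxirane by benzoate at the unsubstituted CH2 (SN2 at C7), with benzoic acid as the proton source for the tertiary alkoxide; the C1–O bond is not broken, so the C1 configuration from step 7 is retained.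

Step 9
Reactants: 17 [(1S,2R,5R,6S)-5-(benzyloxy)-2,6-bis[(tert-butyldimethylsilyl)oxy]-1-hydroxycyclohexyl]methyl benzoate
Product: 18 [(1S,2R,5R,6S)-2,6-bis[(tert-butyldimethylsilyl)oxy]-1,5-dihydroxycyclohexyl]methyl benzoate
Conditions: H2 (1 atm), 10% Pd/C, EtOAc, rt
Reagents that add atoms: none
Why: Hydrogenolysis of the benzyl ether on palladium on carbon frees the C5 hydroxyl, while the alkyl benzoate, the silyl ethers and the tertiary alcohol are inert to hydrogen in ethyl acetate.

Step 10
Reactants: 18 [(1S,2R,5R,6S)-2,6-bis[(tert-butyldimethylsilyl)oxy]-1,5-dihydroxycyclohexyl]methyl benzoate; 19 benzoyl chloride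
Product: 20 [(1S,2R,5R,6S)-5-(benzoyloxy)-2,6-bis[(tert-butyldimethylsilyl)oxy]-1-hydroxycyclohexyl]methyl benzoate
Conditions: 19 (1.5 equiv), pyridine, DMAP (cat.), CH2Cl2, 0 °C to rt
Reagents that add atoms: none
Why: DMAP-catalysed acylation of the only secondary hydroxyl; the tertiary C1 hydroxyl, flanked by two silyloxy-bearing carbons, should not be acylated under these conditions.

Step 11
Reactants: 20 [(1S,2R,5R,6S)-5-(benzoyloxy)-2,6-bis[(tert-butyldimethylsilyl)oxy]-1-hydroxycyclohexyl]methyl benzoate
Product: 21 [(1S,2R,5R,6S)-5-(benzoyloxy)-1,2,6-trihydroxycyclohexyl]methyl benzoate (target CNP0264996.1)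
Conditions: HF·pyridine, pyridine/THF, 0 °C to rt
Reagents that add atoms: none
Why: Fluoride-mediated cleavage of the two Si–O bonds with buffered HF·pyridine, a weakly acidic medium in which no alkoxide is formed, so neither benzoate should migrate to the freed C2 and C6 hydroxyls.

Compound list

1 | (R)-2-(but-3-en-1-yl)oxirane | C=CCC[C@@H]1CO1 | starting material
2 | trimethylsulfonium iodide | C[S+](C)C.[I-] | starting material
3 | sulfonium alkoxide: dimethyl[(3R)-3-oxidohept-6-en-1-yl]sulfonium inner salt (not isolated) | C[S+](C)CC[C@H]([O-])CCC=C | intermediate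
4 | (R)-hepta-1,6-dien-3-ol | C=C[C@H](O)CCC=C | intermediate
5 | (R)-3-(benzyloxy)hepta-1,6-diene | C=C[C@H](OCc1ccccc1)CCC=C | intermediate
6 | bis-ozonide: 3-[(1R)-1-(benzyloxy)-3-(1,2,4-trioxolan-3-yl)propyl]-1,2,4-trioxolane, epimers at the two ring carbons (not isolated) | C1OC(OO1)[C@H](OCc2ccccc2)CCC3OCOO3 | intermediate
7 | (R)-2-(benzyloxy)pentanedial | O=C[C@H](OCc1ccccc1)CCC=O | intermediate
8 | nitromethane | C[N+](=O)[O-] | starting material
9 | open-chain nitroaldol: (4R)-4-(benzyloxy)-5-hydroxy-6-nitrohexanal, both C5 epimers, drawn for first addition at the formyl group next to the ether carbon (not isolated) | O=CCC[C@@H](OCc1ccccc1)C(O)C[N+](=O)[O-] | intermediate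
10 | (1R,2S,3R,4R)-4-(benzyloxy)-2-nitrocyclohexane-1,3-diol (all four substituents equatorial) | O[C@@H]1CC[C@@H](OCc2ccccc2)[C@H](O)[C@H]1[N+](=O)[O-] | intermediate
11 | (1R,2S,3R,4R)-4-(benzyloxy)-1,3-bis[(tert-butyldimethylsilyl)oxy]-2-nitrocyclohexane | CC(C)(C)[Si](C)(C)O[C@@H]1CC[C@@H](OCc2ccccc2)[C@H](O[Si](C)(C)C(C)(C)C)[C@H]1[N+](=O)[O-] | intermediate
12 | sodium nitronate of 11: sodium (2R,3R,6R)-3-(benzyloxy)-2,6-bis[(tert-butyldimethylsilyl)oxy]cyclohexylideneazinate (not isolated) | [Na+].[O-][N+]([O-])=C1[C@H](O[Si](C)(C)C(C)(C)C)CC[C@@H](OCc2ccccc2)[C@@H]1O[Si](C)(C)C(C)(C)C | intermediate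
13 | (2S,3R,6R)-3-(benzyloxy)-2,6-bis[(tert-butyldimethylsilyl)oxy]cyclohexan-1-one | O=C1[C@H](O[Si](C)(C)C(C)(C)C)CC[C@@H](OCc2ccccc2)[C@@H]1O[Si](C)(C)C(C)(C)C | intermediate
14 | betaine: {[(1S,2R,5R,6S)-5-(benzyloxy)-2,6-bis[(tert-butyldimethylsilyl)oxy]-1-oxidocyclohexyl]methyl}dimethylsulfonium inner salt (not isolated) | C[S+](C)C[C@]1([O-])[C@H](O[Si](C)(C)C(C)(C)C)CC[C@@H](OCc2ccccc2)[C@@H]1O[Si](C)(C)C(C)(C)C | intermediate
15 | (3S,4S,5R,8R)-5-(benzyloxy)-4,8-bis[(tert-butyldimethylsilyl)oxy]-1-oxaspiro[2.5]octane | C1O[C@]12[C@H](O[Si](C)(C)C(C)(C)C)CC[C@@H](OCc3ccccc3)[C@@H]2O[Si](C)(C)C(C)(C)C | intermediate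
16 | benzoic acid | OC(=O)c1ccccc1 | starting material
17 | [(1S,2R,5R,6S)-5-(benzyloxy)-2,6-bis[(tert-butyldimethylsilyl)oxy]-1-hydroxycyclohexyl]methyl benzoate | O=C(OC[C@]1(O)[C@H](O[Si](C)(C)C(C)(C)C)CC[C@@H](OCc2ccccc2)[C@@H]1O[Si](C)(C)C(C)(C)C)c1ccccc1 | intermediate
18 | [(1S,2R,5R,6S)-2,6-bis[(tert-butyldimethylsilyl)oxy]-1,5-dihydroxycyclohexyl]methyl benzoate | O=C(OC[C@]1(O)[C@H](O[Si](C)(C)C(C)(C)C)CC[C@@H](O)[C@@H]1O[Si](C)(C)C(C)(C)C)c1ccccc1 | intermediate
19 | benzoyl chloride | O=C(Cl)c1ccccc1 | starting material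
20 | [(1S,2R,5R,6S)-5-(benzoyloxy)-2,6-bis[(tert-butyldimethylsilyl)oxy]-1-hydroxycyclohexyl]methyl benzoate | O=C(OC[C@]1(O)[C@H](O[Si](C)(C)C(C)(C)C)CC[C@@H](OC(=O)c2ccccc2)[C@@H]1O[Si](C)(C)C(C)(C)C)c1ccccc1 | intermediate
21 | [(1S,2R,5R,6S)-5-(benzoyloxy)-1,2,6-trihydroxycyclohexyl]methyl benzoate | O=C(OC[C@]1(O)[C@H](O)CC[C@@H](OC(=O)c2ccccc2)[C@@H]1O)c1ccccc1 | target

Total step count: 11. Longest linear sequence: 11 steps (1 to 21).

Steps most likely to fail

Step 4. Equilibration may stop short, so that epimers at C2 and C6 persist, and the sequence may stall after the first addition through reversible hemiacetal formation. The fallback moves the stereochemical correction from the Henry step to the ketone stage. It sets out from 7, which is cyclised with nitromethane under short, cold, kinetic conditions (NaOMe, MeOH, 0 °C, acid quench) to the mixture of nitro-diol epimers F1. Silylation as in step 5 gives the bis-silyl ether mixture F2, and the Nef sequence of step 6 takes it through the nitronate mixture F3 to the epimeric ketones F4. C2 and C6 are then both α to the C1 carbonyl, so enolisation with catalytic DBU (CH2Cl2, 0 °C) should epimerise them to the 2,6-diequatorial arrangement. The fallback comes back to the route at 13.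

Step 6. Nitronate formation at the hindered C1–H may be slow, and the nitronate may lose a neighbouring silyloxy group by β-elimination before it is oxidised. The fallback reaches the ketone through the amine, without a carbanion at C1. It sets out from 11, which is reduced (NiCl2·6H2O, NaBH4, MeOH, 0 °C) to (1S,2R,3R,6R)-3-(benzyloxy)-2,6-bis[(tert-butyldimethylsilyl)oxy]cyclohexan-1-amine F5. Condensation with 3,5-di-tert-butyl-1,2-benzoquinone (MeOH/THF, rt) and prototropic shift give the N-(3,5-di-tert-butyl-2-hydroxyphenyl) ketimine F6, a quinone-mediated oxidative deamination. Hydrolysis with aqueous oxalic acid brings the fallback back to the route at 13.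

Step 7. Axial delivery of the methylene group may not be selective enough, and the basic ylide may enolise the ketone, which opens β-elimination of the C5 benzyloxy group. The fallback introduces C7 without base and forms the two C–O bonds afterwards. It sets out from 13, which is methylenated (Zn, CH2Br2, TiCl4, THF; Takai–Lombardo) to (1R,3R,4R)-4-(benzyloxy)-1,3-bis[(tert-butyldimethylsilyl)oxy]-2-methylidenecyclohexane F7. Dihydroxylation (OsO4 cat., NMO, acetone/H2O), in which the bulky osmium reagent should approach the exocyclic alkene from the equatorial side, gives (1S,2R,5R,6S)-5-(benzyloxy)-2,6-bis[(tert-butyldimethylsilyl)oxy]-1-(hydroxymethyl)cyclohexan-1-ol F8, with the C1 oxygen equatorial. Selective benzoylation of the primary hydroxyl (19, 2,4,6-collidine, CH2Cl2, −20 °C) brings the fallback back to the route at 17.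

Further compounds

F1 | step 4 | (4R)-4-(benzyloxy)-2-nitrocyclohexane-1,3-diol, mixture of epimers at C1, C2 and C3 | OC1CC[C@@H](OCc2ccccc2)C(O)C1[N+](=O)[O-]
F2 | step 4 | (4R)-4-(benzyloxy)-1,3-bis[(tert-butyldimethylsilyl)oxy]-2-nitrocyclohexane, mixture of epimers at C1, C2 and C3 | CC(C)(C)[Si](C)(C)OC1CC[C@@H](OCc2ccccc2)C(O[Si](C)(C)C(C)(C)C)C1[N+](=O)[O-]
F3 | step 4 | sodium nitronates of F2, mixture of epimers at the two silyloxy-bearing carbons | [Na+].[O-][N+]([O-])=C1C(O[Si](C)(C)C(C)(C)C)CC[C@@H](OCc2ccccc2)C1O[Si](C)(C)C(C)(C)C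
F4 | step 4 | (3R)-3-(benzyloxy)-2,6-bis[(tert-butyldimethylsilyl)oxy]cyclohexan-1-one, mixture of epimers at C2 and C6 | O=C1C(O[Si](C)(C)C(C)(C)C)CC[C@@H](OCc2ccccc2)C1O[Si](C)(C)C(C)(C)C
F5 | step 6 | (1S,2R,3R,6R)-3-(benzyloxy)-2,6-bis[(tert-butyldimethylsilyl)oxy]cyclohexan-1-amine | N[C@H]1[C@H](O[Si](C)(C)C(C)(C)C)CC[C@@H](OCc2ccccc2)[C@@H]1O[Si](C)(C)C(C)(C)C
F6 | step 6 | 2-{[(2R,3R,6R)-3-(benzyloxy)-2,6-bis[(tert-butyldimethylsilyl)oxy]cyclohexylidene]amino}-4,6-di-tert-butylphenol | CC(C)(C)c1cc(N=C2[C@H](O[Si](C)(C)C(C)(C)C)CC[C@@H](OCc3ccccc3)[C@@H]2O[Si](C)(C)C(C)(C)C)c(O)c(c1)C(C)(C)C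
F7 | step 7 | (1R,3R,4R)-4-(benzyloxy)-1,3-bis[(tert-butyldimethylsilyl)oxy]-2-methylidenecyclohexane | C=C1[C@H](O[Si](C)(C)C(C)(C)C)CC[C@@H](OCc2ccccc2)[C@@H]1O[Si](C)(C)C(C)(C)C
F8 | step 7 | (1S,2R,5R,6S)-5-(benzyloxy)-2,6-bis[(tert-butyldimethylsilyl)oxy]-1-(hydroxymethyl)cyclohexan-1-ol | OC[C@]1(O)[C@H](O[Si](C)(C)C(C)(C)C)CC[C@@H](OCc2ccccc2)[C@@H]1O[Si](C)(C)C(C)(C)C
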